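## The problem

The target is a eudesmane, numbered here in the usual way: ring A is C1–C5 and C10, ring B is C5–C10, C14 is the methyl on C10, C15 the methyl on C4, and β is the face of the C10 methyl. Ring A of this trans-fused decalin carries a cis-3α,4α-diol; the secondary oxygen is acylated by (2S,3S)-2,3-epoxy-2-methylbutanoic acid and the tertiary C4 also bears the axial methyl C15. Ring B carries an 8-ketone flanked by a tertiary 7α-hydroxyl, with the C11 dimethylcarbinol on the 7β bond. Seven stereocentres have to be set: C10 (quaternary), C5, C4, C3 and C7 on the bicycle and two in the oxirane of the acyl group. C10 is the anchor: its axial methyl closes the β face of ring A, so oxygen can be brought to C3 and C4 from the α face, and through the rigid ring fusion it decides which bond at C7 is axial. C5 must be fixed relative to C10 before or while ring B closes, and the two oxirane centres are too remote from the core and need reagent control. The fragile parts are the oxirane next to the ester carbonyl (acid, halide), the tertiary α-ketol with a β-hydroxyl at C11 (retro-aldol loss of C11, acyloin shift) and three tertiary alcohols; since only the C3 hydroxyl is secondary, the ester can go on last without protecting groups. The feature that opens the skeleton is the sequence C4(O)–C5–C10: with C4 as a ketone, C5 and C10 are the α- and β-carbons of 3-methylcyclohex-2-en-1-one (its methyl is C14). C9 can then be added to C10 as a nucleophile and C6 to C5 as an electrophile; a vinyl group (C9, C8) and a prenyl group (C6, C7, C11–C13) supply every skeletal carbon except C15 and are placed for closure of ring B between C7 and C8.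

## Retrosynthesis

**Ester C–O bond.** Cutting the acyl–O3 bond of 23 gives tetraol 17 and epoxy acid 21. Bringing the oxirane in ready-made is preferred to epoxidising an unsaturated ester on the core, where neither face would be controlled. 17 is a C15 compound with one secondary hydroxyl, so the forward step only has to acylate a hindered axial alcohol under conditions the oxirane and the ketol survive.

**Epoxy acid.** 21 goes back to epoxy alcohol 20 by adjusting the oxidation level, and 20 to (Z)-allylic alcohol 19 by Sharpless epoxidation, which sets both oxirane centres from an achiral alkene. 19 is the reduction product of angelic acid 18. The forward steps must keep the Z geometry and must not open the oxirane.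

**C3–O and C4–O.** Both oxygens of 17 are removed together to give alkene 16. A syn-dihydroxylation from the α face gives the 3α,4α-diol with the methyl axial. The neighbouring option, adding a methyl nucleophile to a C4 ketone, would come from the equatorial side and give the wrong C4 epimer, and would leave C3 unoxidised.

**C7–O and C11–O.** The diol of 16 is traced to spiro-epoxy ketone 15 and this to the isopropylidene ketone 14. Nucleophilic epoxidation touches only the enone and forms the C7–O bond in the ring-closing step of an enolate, where the axial (α) bond is favoured. An osmium-type dihydroxylation of 14 would attack C3=C4 first and would be expected to approach C7 equatorially. 14 is the conjugated isomer of isopropenyl ketone 13.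

**Ring B, C7–C8.** 13 is opened between C7 and C8 to aldehyde 11, via homoallylic alcohol 12. This is the citronellal-to-isopulegol pattern: a carbonyl-ene reaction of an aldehyde with a trisubstituted alkene six atoms away. The two centres the ene reaction creates (C7, C8) become sp2 again, so no selectivity is asked of it beyond ring size. 11 comes from primary alcohol 10, so the cyclisation and both oxidations can be run in one flask.

**C8 oxygen.** 10 is the anti-Markovnikov hydration product of triene 8. The forward reaction has to pick the monosubstituted vinyl group out of three alkenes, which a bulky dialkylborane does.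

**C4–C15.** The methyl on C4 of 8 is cut to enol triflate 7, and 7 comes from ketone 5 by kinetic enolisation toward C3. This route fixes the double bond at C3–C4; addition of a methyl nucleophile to the ketone followed by dehydration would give olefin mixtures. Removing the ketone this early also means that no second carbonyl has to be told apart from the C8 ketone later.

**C9–C10 and C5–C6.** Ketone 5 is cut at both bonds to the enone core, giving 3-methylcyclohex-2-en-1-one 1, vinylmagnesium bromide 2 and prenyl bromide 3. Compared with stepwise annulation this makes the quaternary centre, the second stereocentre and fourteen of fifteen skeletal carbons in one operation from three commercial compounds. The forward reaction must give one enantioface at C10 (catalyst control) and prenylation trans to vinyl (substrate control, the weaker of the two).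

## Roads not taken

**Alternative 1:** The cut goes through ring B at C5–C10 and C8–C9. A diene A3 (C5=C6–C7=C8, carrying the protected C11 carbinol on C7 and a two-carbon arm on C5) would add to methacrolein A2 in an exo-selective [4+2] reaction under a chiral oxazaborolidinium Lewis acid, giving cyclohexene aldehyde A1.
- Merits: the concerted exo addition fixes C5 relative to C10 together with the absolute configuration, and the ortho/para preferences of the diene match. In relative control at C5/C10 this road is better than the chosen one, which depends on a moderately selective enolate alkylation.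
- Weak points: A3 has to be made in several steps. In A1 ring A does not exist yet: the formyl carbon is C1, the arm supplies C4 and C3, C2 and C15 are missing, and C4 arrives as a plain methylene that must later take both a methyl and a hydroxyl. The ring B alkene lies at C6–C7, so oxygen would have to be moved to C8.
- Comparison: against the better stereocontrol, the chosen plan sets commercial starting materials, all carbons but C15 after one step, and functional groups (C4 ketone, vinyl, prenyl) already in the positions the later steps need.

**Alternative 2:** The cut is the transannular C5–C10 bond. Germacrone A4 would be reduced and acetylated to the C8 acetate A5, and acid would protonate C1, close C5–C10 and shed a C3 proton to give eudesmadienyl acetate A6.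
- Merits: biomimetic, all fifteen carbons and the C8 oxygen come from a natural product, and A6 after deacetylation and oxidation would be dienone 14 of the present route. In step count this road is clearly shorter, about four operations to 14 against six.
- Weak points: A4 is achiral, so all asymmetry has to come from an enantioselective reduction of a hindered cross-conjugated ketone and then be relayed from C8 across a flexible ten-membered ring. Such cyclisations tend to give mixtures of olefin isomers (C3, C4(15), C4(5)) and of ring-fusion isomers, and the triene is prone to Cope rearrangement to an elemane. Supply and purity of A4 are variable.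
- Comparison: the chosen plan sets against the shorter sequence a catalyst-controlled absolute configuration at a quaternary carbon and an unambiguous position for every double bond.

**Alternative 3:** The cut is C5–C6. A prochiral cyclohexadienone A7 with a 2,3-dioxobutyl chain on the quaternary carbon would close by an amine–thiourea-catalysed Michael addition of the dione methyl onto one enone arm, giving bicyclic trione A8.
- Merits: a short precursor, organocatalytic desymmetrisation that sets C10 and C5 together, C7 and C8 already oxidised, and an enone left in ring A for work at C3/C4. For catalytic enantiocontrol this road is at least as good as the chosen one.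
- Weak points: the closure can only give the cis ring fusion, and C5 in A8 is β to the carbonyls, so it cannot be epimerised by enolisation. C11–C13 and C15 are missing; the three-carbon unit would have to be added to one of three ketones, and the ring A oxygen sits on C3 while C4 is a methylene.
- Comparison: the chosen plan has the weaker control at C5 but aims directly at the trans fusion and carries C11–C13 from the start.

Key step: step 1

Assumption: the antipode of the imidazolinium ligand in step 1 is the one that gives the 3R enolate 4; the sense of induction has to be matched once by experiment.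

## Route

Step 1
Reactants: 1 3-methylcyclohex-2-en-1-one; 2 vinylmagnesium bromide; 3 1-bromo-3-methylbut-2-ene (prenyl bromide)
Product: 5 (2R,3R)-3-ethenyl-3-methyl-2-(3-methylbut-2-en-1-yl)cyclohexan-1-one, via bromomagnesium enolate 4 (not isolated)
Conditions: CuCl (5 mol%), chiral C2-symmetric imidazolinium chloride (carbene precursor, 6 mol%), Et2O, −30 °C, 2 (1.3 equiv, THF solution diluted with Et2O) added slowly; then DMPU, 3 (2 equiv), −30 → 23 °C
Reagents that add atoms: none
Why: Copper-catalysed asymmetric conjugate addition with enolate alkylation: the carbene-ligated monovalent copper is transmetalated by 2, the vinylcopper species binds the enone, oxidative addition at the β-carbon gives a trivalent copper intermediate and reductive elimination forms C9–C10; the regiodefined enolate 4 is then C-alkylated by 3 at its primary carbon to form C5–C6. The closest known reaction type is the carbene–copper-catalysed addition of Grignard reagents to 3-substituted cyclohexenones that creates a quaternary centre, with trapping of the magnesium enolate by an allylic halide. No ring is closed. C10 is set by the chiral carbene ligand, which selects the enone face; C5 is set by the substrate, the electrophile entering axially and anti to the pseudo-axial vinyl group of the half-chair enolate, that is trans to vinyl and cis to methyl. The step needs 1,4- over 1,2-addition (copper, slow addition of 2), C- over O-alkylation and attack at the primary end of 3 (DMPU loosens the magnesium enolate), and no enolate equilibration (excess 3, low temperature). Because methyl and vinyl differ little in size, only a moderate preference for the trans isomer is expected; the isomers are to be separated at this stage and the unwanted one can be re-equilibrated through its enolate and recycled.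

Step 2
Reactants: 5 (2R,3R)-3-ethenyl-3-methyl-2-(3-methylbut-2-en-1-yl)cyclohexan-1-one
Product: 7 (5R,6R)-5-ethenyl-5-methyl-6-(3-methylbut-2-en-1-yl)cyclohex-1-en-1-yl trifluoromethanesulfonate, via potassium enolate 6 (not isolated)
Conditions: KN(SiMe3)2 (1.1 equiv), THF, −78 °C; then PhNTf2, −78 → 0 °C
Reagents that add atoms: N-phenylbis(trifluoromethanesulfonimide), O=S(=O)(N(c1ccccc1)S(=O)(=O)C(F)(F)F)C(F)(F)F
Why: Enol triflate formation: kinetic deprotonation should take the unhindered C3 methylene and not the tertiary C5–H next to the quaternary carbon, and O-sulfonylation fixes the double bond at C3–C4; a slight excess of base prevents proton exchange at C5, so no stereocentre is touched.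

Step 3
Reactants: 7 (5R,6R)-5-ethenyl-5-methyl-6-(3-methylbut-2-en-1-yl)cyclohex-1-en-1-yl trifluoromethanesulfonate
Product: 8 (5R,6S)-5-ethenyl-1,5-dimethyl-6-(3-methylbut-2-en-1-yl)cyclohex-1-ene
Conditions: MeMgBr, Fe(acac)3 (5 mol%), THF/NMP, −30 → 0 °C
Reagents that add atoms: methylmagnesium bromide, C[Mg]Br
Why: Iron-catalysed Kumada-type coupling of an alkenyl triflate with a methyl Grignard reagent puts C15 on C4 without moving the double bond; the other alkenes are spectators and the descriptor at the ring-fusion carbon changes to S only through the priority rules.

Step 4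
Reactants: 8 (5R,6S)-5-ethenyl-1,5-dimethyl-6-(3-methylbut-2-en-1-yl)cyclohex-1-ene
Product: 10 2-[(1R,2R)-1,3-dimethyl-2-(3-methylbut-2-en-1-yl)cyclohex-3-en-1-yl]ethan-1-ol, via alkylborane 9 (not isolated)
Conditions: 9-BBN, THF, 0 → 40 °C; then NaOH, H2O2, 0 → 23 °C
Reagents that add atoms: hydrogen peroxide, OO
Why: Hydroboration–oxidation: the bulky borane should add only to the monosubstituted vinyl group, boron going to the terminal carbon C8, and leave both trisubstituted alkenes alone; oxidation with retention gives the primary alcohol.

Step 5
Reactants: 10 2-[(1R,2R)-1,3-dimethyl-2-(3-methylbut-2-en-1-yl)cyclohex-3-en-1-yl]ethan-1-ol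
Product: 13 5α-eudesma-3,11-dien-8-one (7β-isopropenyl), via aldehyde 11 (not isolated), via homoallylic alcohol 12 (not isolated)
Conditions: pyridinium chlorochromate (C5H5NH)[CrO3Cl] (3 equiv), CH2Cl2, 23 °C
Reagents that add atoms: none
Why: Chlorochromate oxidative cyclisation: the alcohol is oxidised to aldehyde 11, the acidic oxidant promotes an intramolecular carbonyl-ene reaction with the prenyl alkene through a chair transition state that closes ring B between C7 and C8, and alcohol 12 is oxidised in the same flask; the known conversion of citronellol into isopulegone is the direct model and the quaternary C10 should help closure. The centres formed at C7 and C8 need no control because both become sp2 in the next steps.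

Step 6
Reactants: 13 5α-eudesma-3,11-dien-8-one (7β-isopropenyl)
Product: 15 7α,11-epoxy-5α-eudesm-3-en-8-one, via conjugated dienone 14 (not isolated)
Conditions: NaOH (cat.), MeOH, 23 °C; then 30% H2O2, 0 → 23 °C
Reagents that add atoms: hydrogen peroxide, OO
Why: Base moves the double bond into conjugation and Weitz–Scheffer epoxidation follows: hydroperoxide adds to C11 and the enolate closes onto oxygen through the axial α face of C7 (chair-like closure, only hydrogens syn-axial), which should give the 7α oxygen; the isolated C3=C4 alkene does not react with the nucleophilic oxidant and consumption of 14 pulls the isomerisation to completion.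

Step 7
Reactants: 15 7α,11-epoxy-5α-eudesm-3-en-8-one
Product: 16 7α,11-dihydroxy-5α-eudesm-3-en-8-one
Conditions: HClO4 (dilute aq.), THF, 0 → 23 °C
Reagents that add atoms: water, O
Why: Acid-catalysed epoxide hydration: the oxirane should open at the tertiary C11, remote from the carbonyl, so the C7–O bond and its α configuration are kept; C11 is not stereogenic.

Step 8
Reactants: 16 7α,11-dihydroxy-5α-eudesm-3-en-8-one
Product: 17 (3R,4S,5R,7S,10R)-3α,4α,7α,11-tetrahydroxy-5α-eudesman-8-one
Conditions: OsO4 (2 mol%), NMO, acetone/H2O, 23 °C
Reagents that add atoms: osmium tetroxide, O=[Os](=O)(=O)=O; N-methylmorpholine N-oxide, C[N+]1([O-])CCOCC1; water, O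
Why: Upjohn syn-dihydroxylation: the axial C10 methyl is syn-axial to C4 on the β face, so the oxidant should add to C3=C4 from the α face and give the 3α,4α-diol with C15 axial; the ketol and the tertiary alcohols are inert.

Step 9
Reactants: 18 angelic acid, (Z)-2-methylbut-2-enoic acid
Product: 19 (Z)-2-methylbut-2-en-1-ol
Conditions: LiAlH4, Et2O, 0 °C
Reagents that add atoms: none
Why: Hydride reduction of the carboxylic acid; the low temperature and absence of acid keep the Z geometry.

Step 10
Reactants: 19 (Z)-2-methylbut-2-en-1-ol
Product: 20 [(2R,3S)-2,3-dimethyloxiran-2-yl]methanol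
Conditions: Ti(OiPr)4 (10 mol%), D-(−)-diisopropyl tartrate (12 mol%), t-BuOOH, 4 Å MS, CH2Cl2, −20 °C
Reagents that add atoms: tert-butyl hydroperoxide, CC(C)(C)OO
Why: Sharpless asymmetric epoxidation: the titanium tartrate complex delivers oxygen to one face of the allylic alcohol, the D-tartrate giving the (2R,3S) oxirane (mirror image of the L-tartrate product), and the cis relation of the alkene substituents is carried over.

Step 11
Reactants: 20 [(2R,3S)-2,3-dimethyloxiran-2-yl]methanol
Product: 21 (2S,3S)-2,3-dimethyloxirane-2-carboxylic acid
Conditions: RuCl3 (2 mol%), NaIO4, MeCN/EtOAc/H2O, 0 → 23 °C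
Reagents that add atoms: water, O; sodium periodate, [Na+].[O-]I(=O)(=O)=O
Why: Ruthenium tetroxide oxidation (catalytic RuCl3, periodate as terminal oxidant) is the standard way from 2,3-epoxy alcohols to glycidic acids; neither stereocentre is touched, and C2 changes from R to S only because the carboxyl group outranks C3.

Step 12
Reactants: 17 (3R,4S,5R,7S,10R)-3α,4α,7α,11-tetrahydroxy-5α-eudesman-8-one; 21 (2S,3S)-2,3-dimethyloxirane-2-carboxylic acid
Product: 23 (3R,4S,5R,7S,10R)-4α,7α,11-trihydroxy-8-oxo-5α-eudesman-3α-yl (2S,3S)-2,3-dimethyloxirane-2-carboxylate, via mixed anhydride 22 (not isolated)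
Conditions: 21, 2,4,6-trichlorobenzoyl chloride, Et3N, toluene, 23 °C; then 17, DMAP, 23 → 50 °C
Reagents that add atoms: none
Why: Yamaguchi esterification: the C3 hydroxyl is the only secondary one and the three tertiary hydroxyls should not acylate, so no protecting group is needed; the mildly basic conditions should spare the oxirane and the ketol, and no stereocentre is involved.

## Compound list

1 | 3-methylcyclohex-2-en-1-one | CC1=CC(=O)CCC1 | starting material
2 | vinylmagnesium bromide | C=C[Mg]Br | starting material
3 | 1-bromo-3-methylbut-2-ene (prenyl bromide) | CC(C)=CCBr | starting material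
4 | bromomagnesium (3R)-3-ethenyl-3-methylcyclohex-1-en-1-olate (not isolated) | Br[Mg]OC1=C[C@@](C)(C=C)CCC1 | intermediate
5 | (2R,3R)-3-ethenyl-3-methyl-2-(3-methylbut-2-en-1-yl)cyclohexan-1-one | C1CC[C@](C)(C=C)[C@@H](CC=C(C)C)C1=O | intermediate
6 | potassium (5R,6R)-5-ethenyl-5-methyl-6-(3-methylbut-2-en-1-yl)cyclohex-1-en-1-olate (not isolated) | [K]OC1=CCC[C@](C)(C=C)[C@H]1CC=C(C)C | intermediate
7 | (5R,6R)-5-ethenyl-5-methyl-6-(3-methylbut-2-en-1-yl)cyclohex-1-en-1-yl trifluoromethanesulfonate | FC(F)(F)S(=O)(=O)OC1=CCC[C@](C)(C=C)[C@H]1CC=C(C)C | intermediate
8 | (5R,6S)-5-ethenyl-1,5-dimethyl-6-(3-methylbut-2-en-1-yl)cyclohex-1-ene | CC1=CCC[C@](C)(C=C)[C@H]1CC=C(C)C | intermediate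
9 | 9-{2-[1,3-dimethyl-2-(3-methylbut-2-en-1-yl)cyclohex-3-en-1-yl]ethyl}-9-borabicyclo[3.3.1]nonane, ring centres as in 8 (not isolated) | CC1=CCC[C@](C)(CCB2C3CCCC2CCC3)[C@H]1CC=C(C)C | intermediate
10 | 2-[(1R,2R)-1,3-dimethyl-2-(3-methylbut-2-en-1-yl)cyclohex-3-en-1-yl]ethan-1-ol | CC1=CCC[C@](C)(CCO)[C@H]1CC=C(C)C | intermediate
11 | 2-[(1R,2R)-1,3-dimethyl-2-(3-methylbut-2-en-1-yl)cyclohex-3-en-1-yl]acetaldehyde (not isolated) | CC1=CCC[C@](C)(CC=O)[C@H]1CC=C(C)C | intermediate
12 | 5α-eudesma-3,11-dien-8α-ol, 7β-isopropenyl, 10β-methyl (not isolated) | CC1=CCC[C@]2(C)C[C@H](O)[C@@H](C(C)=C)C[C@@H]12 | intermediate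
13 | 5α-eudesma-3,11-dien-8-one, 7β-isopropenyl, 10β-methyl | CC1=CCC[C@]2(C)CC(=O)[C@@H](C(C)=C)C[C@@H]12 | intermediate
14 | 5α-eudesma-3,7(11)-dien-8-one, 10β-methyl (not isolated) | CC1=CCC[C@]2(C)CC(=O)C(=C(C)C)C[C@@H]12 | intermediate
15 | 7α,11-epoxy-5α-eudesm-3-en-8-one | CC1=CCC[C@]2(C)CC(=O)[C@]3(OC3(C)C)C[C@@H]12 | intermediate
16 | 7α,11-dihydroxy-5α-eudesm-3-en-8-one | CC1=CCC[C@]2(C)CC(=O)[C@@](O)(C(C)(C)O)C[C@@H]12 | intermediate
17 | (3R,4S,5R,7S,10R)-3α,4α,7α,11-tetrahydroxy-5α-eudesman-8-one (4β-methyl) | O[C@@H]1CC[C@]2(C)CC(=O)[C@@](O)(C(C)(C)O)C[C@H]2[C@]1(C)O | intermediate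
18 | angelic acid, (Z)-2-methylbut-2-enoic acid | C/C=C(/C)C(=O)O | starting material
19 | (Z)-2-methylbut-2-en-1-ol | C/C=C(/C)CO | intermediate
20 | [(2R,3S)-2,3-dimethyloxiran-2-yl]methanol | C[C@@H]1O[C@]1(C)CO | intermediate
21 | (2S,3S)-2,3-dimethyloxirane-2-carboxylic acid | C[C@@H]1O[C@]1(C)C(=O)O | intermediate
22 | (2S,3S)-2,3-dimethyloxirane-2-carboxylic 2,4,6-trichlorobenzoic anhydride (not isolated) | C[C@@H]1O[C@]1(C)C(=O)OC(=O)c2c(Cl)cc(Cl)cc2Cl | intermediate
23 | (3R,4S,5R,7S,10R)-4α,7α,11-trihydroxy-8-oxo-5α-eudesman-3α-yl (2S,3S)-2,3-dimethyloxirane-2-carboxylate | C[C@@H]1O[C@]1(C)C(=O)O[C@@H]1CC[C@]2(C)CC(=O)[C@@](O)(C(C)(C)O)C[C@H]2[C@]1(C)O | target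

## Step count and least certain steps

Total: 12 steps. Longest linear sequence: 9 steps (steps 1–8 and 12). The acid 21 is made in 3 steps (9–11).

**Step 1 (key step).** The most likely failure is weak facial discrimination in the alkylation of enolate 4, because the methyl and vinyl groups on the neighbouring quaternary carbon are of similar size. The second concern is erosion of enantioface selection with a small sp2 Grignard reagent. The main route has no later point at which C5 can be corrected, since C4 stops being a carbonyl in step 2.

The fallback replaces kinetic control by thermodynamic control after ring B is closed. It sets out from 5, used as its mixture of C5 epimers.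
- Hydroboration of the vinyl group with 9-BBN and oxidative work-up would give the keto alcohol (2R,3R)-3-(2-hydroxyethyl)-3-methyl-2-(3-methylbut-2-en-1-yl)cyclohexan-1-one F1. Any ketone reduced by the borane is restored in the next operation.
- Dess–Martin oxidation would give the keto aldehyde 2-[(1R,2R)-1-methyl-2-(3-methylbut-2-en-1-yl)-3-oxocyclohexyl]acetaldehyde F2.
- A carbonyl-ene cyclisation with Me2AlCl at −78 °C closes ring B in both epimeric series. Treatment of the crude product with NaOMe in MeOH then equilibrates C5 next to the C4 ketone, and the trans-fused decalone 8α-hydroxy-15-nor-5α-eudesm-11-en-4-one F3 should dominate. F3 to F6 are drawn for the all-equatorial ring B isomer; epimers at C7 and C8 converge later.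
- Silylation (TBSCl, imidazole) gives the ether 8α-(tert-butyldimethylsilyloxy)-15-nor-5α-eudesm-11-en-4-one F4.
- Kinetic enolisation toward C3 and trapping with PhNTf2 gives the enol triflate 8α-(tert-butyldimethylsilyloxy)-15-nor-5α-eudesma-3,11-dien-4-yl trifluoromethanesulfonate F5.
- Iron-catalysed coupling with MeMgBr gives the diene 8α-(tert-butyldimethylsilyloxy)-5α-eudesma-3,11-diene F6.
- Fluoride (Bu4NF) releases alcohol 12, and its oxidation with pyridinium chlorochromate or by the Dess–Martin method rejoins the route at 13.

**Step 5.** The one-flask sequence may stall or stray: the acid-promoted ene step competes with Prins-type attack of the aldehyde on the C3=C4 alkene and with further oxidation by the excess chromium reagent. The fallback separates the three events. It sets out from 10: Dess–Martin oxidation to 11, which is isolated; a Lewis-acid carbonyl-ene reaction of 11 with Me2AlCl in CH2Cl2 at −78 °C to 12; and Dess–Martin oxidation of 12, returning at 13. No compound outside the list is made.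

**Step 6.** The ring closure of the hydroperoxide adduct may show poor facial selectivity at C7, and addition of hydroperoxide to the crowded, fully substituted enone may be slow. The fallback avoids the oxirane and with it the acid step 7. It sets out from 13.
- KOtBu in THF/t-BuOH generates the extended enolate by removing the doubly activated C7 proton, and O2 with P(OEt)3 oxygenates it at C7 from the axial α face. This would give the ketol 7α-hydroxy-5α-eudesma-3,11-dien-8-one F7.
- Mukaiyama hydration (Co(acac)2, PhSiH3, O2) of the 1,1-disubstituted alkene, which reacts ahead of the trisubstituted C3=C4 alkene, returns to the route at 16.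

**Step 12.** Acylation of the axial C3 hydroxyl, which sits next to the fully substituted C4, may be slow, so that the activated acid is lost to opening of its oxirane by chloride or DMAP. The fallback moves the epoxidation to the end. It sets out from 17.
- Yamaguchi esterification with angelic acid 18, whose mixed anhydride carries no oxirane, would give the angelate 4α,7α,11-trihydroxy-8-oxo-5α-eudesman-3α-yl (Z)-2-methylbut-2-enoate F8.
- Epoxidation of the unsaturated ester with dimethyldioxirane, or with a chiral ketone-derived dioxirane for reagent control, followed by separation from the (2R,3R) diastereomer, arrives at 23.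

## Further compounds

F1 | step 1 | (2R,3R)-3-(2-hydroxyethyl)-3-methyl-2-(3-methylbut-2-en-1-yl)cyclohexan-1-one | O=C1CCC[C@](C)(CCO)[C@H]1CC=C(C)C
F2 | step 1 | 2-[(1R,2R)-1-methyl-2-(3-methylbut-2-en-1-yl)-3-oxocyclohexyl]acetaldehyde | O=C1CCC[C@](C)(CC=O)[C@H]1CC=C(C)C
F3 | step 1 | 8α-hydroxy-15-nor-5α-eudesm-11-en-4-one (7β-isopropenyl, 10β-methyl) | O=C1CCC[C@]2(C)C[C@H](O)[C@@H](C(C)=C)C[C@@H]12
F4 | step 1 | 8α-(tert-butyldimethylsilyloxy)-15-nor-5α-eudesm-11-en-4-one | O=C1CCC[C@]2(C)C[C@H](O[Si](C)(C)C(C)(C)C)[C@@H](C(C)=C)C[C@@H]12
F5 | step 1 | 8α-(tert-butyldimethylsilyloxy)-15-nor-5α-eudesma-3,11-dien-4-yl trifluoromethanesulfonate | FC(F)(F)S(=O)(=O)OC1=CCC[C@]2(C)C[C@H](O[Si](C)(C)C(C)(C)C)[C@@H](C(C)=C)C[C@@H]12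
F6 | step 1 | 8α-(tert-butyldimethylsilyloxy)-5α-eudesma-3,11-diene | CC1=CCC[C@]2(C)C[C@H](O[Si](C)(C)C(C)(C)C)[C@@H](C(C)=C)C[C@@H]12
F0 | step 5 | none | none
F7 | step 6 | 7α-hydroxy-5α-eudesma-3,11-dien-8-one | CC1=CCC[C@]2(C)CC(=O)[C@@](O)(C(C)=C)C[C@@H]12
F8 | step 12 | 4α,7α,11-trihydroxy-8-oxo-5α-eudesman-3α-yl (Z)-2-methylbut-2-enoate | C/C=C(/C)C(=O)O[C@@H]1CC[C@]2(C)CC(=O)[C@@](O)(C(C)(C)O)C[C@H]2[C@]1(C)O
A1 | alternative 1 | trans-1-methyl-2-[2-(tert-butyldimethylsilyloxy)ethyl]-4-[2-(triethylsilyloxy)propan-2-yl]cyclohex-3-ene-1-carbaldehyde | O=C[C@]1(C)CCC(C(C)(C)O[Si](CC)(CC)CC)=C[C@H]1CCO[Si](C)(C)C(C)(C)C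
A2 | alternative 1 | methacrolein (2-methylprop-2-enal) | CC(=C)C=O
A3 | alternative 1 | (E)-1-(tert-butyldimethylsilyloxy)-6-methyl-5-methylidene-6-(triethylsilyloxy)hept-3-ene | C=C(C(C)(C)O[Si](CC)(CC)CC)/C=C/CCO[Si](C)(C)C(C)(C)C
A4 | alternative 2 | germacrone, (1(10)E,4E)-germacra-1(10),4,7(11)-trien-8-one | C/C1=C\CC/C(C)=C/CC(=C(C)C)C(=O)C1
A5 | alternative 2 | (8R,1(10)E,4E)-germacra-1(10),4,7(11)-trien-8-yl acetate | C/C1=C\CC/C(C)=C/CC(=C(C)C)[C@H](OC(C)=O)C1
A6 | alternative 2 | (8R)-5α-eudesma-3,7(11)-dien-8-yl acetate (10β-methyl) | C1CC[C@]2(C)C[C@@H](OC(C)=O)C(=C(C)C)C[C@H]2C(C)=1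
A7 | alternative 3 | 4-(2,3-dioxobutyl)-4-methylcyclohexa-2,5-dien-1-one | CC(=O)C(=O)CC1(C)C=CC(=O)C=C1
A8 | alternative 3 | cis-fused 11,12,13,15-tetranoreudesm-1-ene-3,7,8-trione (5β-H, 10β-methyl) | O=C1C=C[C@]2(C)CC(=O)C(=O)C[C@@H]2C1
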